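Assumption: the target has no stereocentre and no E/Z element (mirror plane through C1, C4 and the carbonyl; each alkene ends in two methyl groups), so "single enantiomer" is taken to mean the one achiral constitution given.

## Structural features

The target is a benzophenone: an unsubstituted phenyl ring is joined through the ketone carbon to a fully substituted benzene ring (C1–C6). On that ring C1 carries the benzoyl group, C2 and C6 carry free hydroxyls that chelate the ketone, C3 and C5 carry 3-methylbut-2-enyl (prenyl) chains and C4 carries the methoxy group, so O- and C-substituents alternate as in an acylphloroglucinol. There is no stereocentre, so nothing has to be set or protected stereochemically. Fragile elements are the two trisubstituted alkenes, each next to a free phenol (acid closes 2,2-dimethylchromans; hydrogenation and electrophilic oxidants attack them), and the very electron-rich ring. The real difficulty is regio- and chemoselectivity: two C5 chains must be bonded through carbon to C3 and C5 of an ambident phloroglucinol nucleus that otherwise gives O-alkyl, mono-alkyl and gem-dialkyl (dearomatised) products, and O4 must end up methylated while O2 and O6 stay free. The feature the key step exploits is that each prenylated carbon (C3, C5) is ortho to a phenolic oxygen (O2, O6) whose only other ortho carbon, C1, is blocked by the benzoyl group. A C5 unit tethered to O2 or O6 through its tertiary carbon can therefore be handed on to C3 or C5 alone by a [3,3] shift, arriving as the linear prenyl chain. The symmetry of the ring lets both chains be delivered in one operation.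

## Logic of the disconnections

9 ⇒ 5. The bonds cut are C3–C1' and C5–C1' (ring carbon to the CH2 of each prenyl chain); each C5 unit is reconnected through its tertiary carbon to O2 or O6 (double retro-[3,3]). In one sentence, the route is a double aromatic Claisen rearrangement of the bis(1,1-dimethylallyl) ether 5. The cut is made here because intramolecular delivery from oxygen fixes both the site (only C3 and C5 are open ortho positions) and the number of chains (one per oxygen), which intermolecular alkylation cannot do. The gain is that both C–C bonds, the two free chelated hydroxyls and the final substitution pattern appear in one protecting-group-free isomerisation of a symmetric ether. The demand is that both shifts go to C3/C5 and not through C1, under neutral, acid-free conditions that spare the ortho-prenylphenol.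

5 ⇒ 4. No skeletal bond is cut; the two terminal vinyl groups are traced back to ethynyl groups. A tertiary allyl aryl ether cannot be made by direct substitution, whereas the tertiary propargyl ether can. The gain is access to the hindered O–C(CH3)2 linkage by a reliable reaction. The demand is a semi-hydrogenation that stops at the alkene, leaves the diaryl ketone alone and is run cold, because heating 4 itself would give chromenes.

4 ⇒ 2 + 3. The bonds cut are O2–C and O6–C (two ether bonds to the tertiary propargylic carbon). The gain is a return to a symmetric dihydroxybenzophenone and a commercial C5 chloride. The demand is O-alkylation of both hydroxyls flanking the carbonyl, one of which is always chelated, by a tertiary electrophile.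

2 ⇒ 1. The bond cut is O4–CH3. O4–H is para to the carbonyl, the most acidic hydroxyl and the only one that is never chelated, so it can be capped first; this also leaves exactly the two oxygens that must carry the C5 units. The gain is a commercial, symmetric starting material. The demand is mono-methylation at O4 without touching O2/O6.

## Other disconnections considered

Alternative 1: (the first that comes to mind) The same C3–C1' and C5–C1' bonds are cut heterolytically with the arene as nucleophile. The forward key step is base-mediated double C-alkylation of the phenolate of 1 with a prenyl halide to phenyl[2,4,6-trihydroxy-3,5-bis(3-methylbut-2-en-1-yl)phenyl]methanone A1, then O4-methylation (or the same alkylation on 2). The phenolate is ambident and the product is more electron-rich than the substrate, so O-prenyl ethers, mono-prenyl and gem-diprenyl dearomatised products are all expected to compete. In A1, O4–H is flanked by two chains, which should erode the methylation selectivity. The chosen plan fixes site and stoichiometry intramolecularly.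

Alternative 2: The C1–C(=O) bond is cut last. The forward key step is a photo-Fries (or anionic Fries) shift of the benzoyl group from oxygen to the only free ring carbon in 3-hydroxy-5-methoxy-4,6-bis(3-methylbut-2-en-1-yl)phenyl benzoate A3, made from 5-methoxy-4,6-bis(3-methylbut-2-en-1-yl)benzene-1,3-diol A2. This moves the real problem into A2, which needs the same double C-prenylation on a core with no blocking group, where the carbon between the two hydroxyls is the most nucleophilic site. A radical-pair photoreaction beside two alkenes and a light-absorbing chelated product is also hard to defend, and a Lewis-acid Fries would close chromans. The chosen plan uses the benzoyl group itself as the blocking group.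

Alternative 3: The ring bonds C2–C3 and C4–C5 are cut (de novo arene). The forward key step is a thermal cyclobutenone–ynol ether benzannulation (4π-opening to a vinylketene, [2+2], 4π-opening, 6π-closure). It would join 2-(3-methylbut-2-en-1-yl)-3-[(triisopropylsilyl)oxy]cyclobut-2-en-1-one A4 with 1-methoxy-5-methylhex-4-en-1-yne A5 to give 3-methoxy-2,4-bis(3-methylbut-2-en-1-yl)-5-[(triisopropylsilyl)oxy]phenol A6, followed by benzoylation at the last free carbon and desilylation. The regiochemistry would be fully programmed, but A4 and A5 each need several steps, 3-oxygenated cyclobutenones open sluggishly, and the late benzoylation of A6 has to avoid the Lewis acids that cyclise prenylphenols. The route would be at least twice as long as the chosen one for a target whose ring is commercially available.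

Key step: step 4

## Route

Step 1
Reactants: 1 phenyl(2,4,6-trihydroxyphenyl)methanone
Product: 2 (2,6-dihydroxy-4-methoxyphenyl)(phenyl)methanone
Conditions: Me2SO4 (1.0 equiv), K2CO3 (1.0 equiv), acetone, 0 °C to rt
Reagents that add atoms: dimethyl sulfate, COS(=O)(=O)OC
Why: Williamson O-methylation under substrate control: O4–H is para to the carbonyl (vinylogous acid), the most acidic hydroxyl and never chelated, so with one equivalent of base and electrophile the mono-anion should be alkylated at O4, while O2–H/O6–H are held back by hydrogen bonding to the ketone.

Step 2
Reactants: 2 (2,6-dihydroxy-4-methoxyphenyl)(phenyl)methanone; 3 3-chloro-3-methylbut-1-yne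
Product: 4 {4-methoxy-2,6-bis[(2-methylbut-3-yn-2-yl)oxy]phenyl}(phenyl)methanone
Conditions: 3 (3 equiv), DBU (3 equiv), CuCl2·2H2O (1 mol%), MeCN, 0 °C to rt
Reagents that add atoms: none
Why: Copper-catalysed propargylic etherification of phenols: the copper acetylide of 3 ionises to a stabilised propargyl/allenylidene cation equivalent that the amidinium phenoxide captures at the tertiary carbon, which is why a tertiary centre can be etherified; DBU deprotonates the chelated hydroxyl as well, and the low temperature prevents premature sigmatropic chemistry of the aryl propargyl ether.

Step 3
Reactants: 4 {4-methoxy-2,6-bis[(2-methylbut-3-yn-2-yl)oxy]phenyl}(phenyl)methanone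
Product: 5 {4-methoxy-2,6-bis[(2-methylbut-3-en-2-yl)oxy]phenyl}(phenyl)methanone
Conditions: H2 (1 atm), Lindlar catalyst (Pd/CaCO3, Pb-poisoned), quinoline, EtOAc, rt, stopped after 2 equiv H2
Reagents that add atoms: none
Why: Lindlar semi-hydrogenation: terminal alkynes bind to and are reduced on the poisoned palladium much faster than the resulting monosubstituted alkenes; the diaryl ketone and the aryl ethers are inert under these conditions, and room temperature keeps the tertiary allyl ether from rearranging before isolation.

Step 4
Reactants: 5 {4-methoxy-2,6-bis[(2-methylbut-3-en-2-yl)oxy]phenyl}(phenyl)methanone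
Product: 9 [2,6-dihydroxy-4-methoxy-3,5-bis(3-methylbut-2-en-1-yl)phenyl](phenyl)methanone, via first dienone 6 (not isolated), via mono-prenyl phenol 7 (not isolated), via second dienone 8 (not isolated)
Conditions: PhNEt2 (degassed), 160–180 °C, Ar, sealed tube
Reagents that add atoms: none
Why: Double aromatic Claisen rearrangement, the known ortho-shift of aryl 1,1-dimethylallyl ethers to ortho-prenylphenols, run twice in one flask. In each event the O–C(CH3)2 bond breaks while the terminal CH2 of the vinyl group bonds to the free ortho carbon through a six-membered chair-like transition state, so the C5 unit is transposed and arrives as the linear CH2–CH=C(CH3)2 chain (5 to 6, then 7 to 8). Each dienone carries H at the new sp3 carbon and should enolise at once to the phenol (7, then 9), whose new hydroxyl chelates the ketone, which makes each shift irreversible. No ring is closed and no stereocentre remains, since the sp3 carbon of 6 and 8 is lost on aromatisation. The selectivity needed is C3/C5 against the other ortho carbon C1: C1 bears the benzoyl group, a shift to it is hindered and gives a dienone that cannot enolise, so that event is reversible and the flux should drain through C3 and C5. Exactly one C5 unit sits on each of O2 and O6, so the O-prenyl, mono- and gem-diprenyl products of intermolecular alkylation cannot arise, and O4 is already capped as its methyl ether. The tertiary ether carbon lowers the barrier below that of simple allyl ethers, and the basic amine solvent buffers traces of acid that would ionise the tertiary ether or close the ortho-prenylphenol to a chroman.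

## Compound list

1 | phenyl(2,4,6-trihydroxyphenyl)methanone | O=C(c1ccccc1)c1c(O)cc(O)cc1O | starting material
2 | (2,6-dihydroxy-4-methoxyphenyl)(phenyl)methanone (cotoin) | COc1cc(O)c(C(=O)c2ccccc2)c(O)c1 | intermediate
3 | 3-chloro-3-methylbut-1-yne | CC(C)(Cl)C#C | starting material
4 | {4-methoxy-2,6-bis[(2-methylbut-3-yn-2-yl)oxy]phenyl}(phenyl)methanone | COc1cc(OC(C)(C)C#C)c(C(=O)c2ccccc2)c(OC(C)(C)C#C)c1 | intermediate
5 | {4-methoxy-2,6-bis[(2-methylbut-3-en-2-yl)oxy]phenyl}(phenyl)methanone | COc1cc(OC(C)(C)C=C)c(C(=O)c2ccccc2)c(OC(C)(C)C=C)c1 | intermediate
6 | 2-benzoyl-5-methoxy-6-(3-methylbut-2-en-1-yl)-3-[(2-methylbut-3-en-2-yl)oxy]cyclohexa-2,4-dien-1-one (racemic at C6, transient) | COC1=CC(OC(C)(C)C=C)=C(C(=O)c2ccccc2)C(=O)C1CC=C(C)C | intermediate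
7 | {2-hydroxy-4-methoxy-3-(3-methylbut-2-en-1-yl)-6-[(2-methylbut-3-en-2-yl)oxy]phenyl}(phenyl)methanone | COc1cc(OC(C)(C)C=C)c(C(=O)c2ccccc2)c(O)c1CC=C(C)C | intermediate
8 | 2-benzoyl-3-hydroxy-5-methoxy-4,6-bis(3-methylbut-2-en-1-yl)cyclohexa-2,4-dien-1-one (racemic at C6, transient) | COC1=C(CC=C(C)C)C(O)=C(C(=O)c2ccccc2)C(=O)C1CC=C(C)C | intermediate
9 | [2,6-dihydroxy-4-methoxy-3,5-bis(3-methylbut-2-en-1-yl)phenyl](phenyl)methanone | COc1c(CC=C(C)C)c(O)c(C(=O)c2ccccc2)c(O)c1CC=C(C)C | target

## Step count and least certain steps

Total step count: 4. Longest linear sequence: 4 steps (1 → 2 → 4 → 5 → 9).

Step 4 (key step). The most likely failure is heterolysis of the tertiary allylic C–O bond in competition with the concerted shift, with loss of the C5 unit as a diene and return of a free phenol. Passage through the blocked carbon C1 followed by a Cope shift would place a transposed (1,1-dimethylallyl) chain on the ring, and traces of acid would close the ortho-prenylphenol onto its alkene. The fallback abandons the O→C shift for a polarity-reversed cross-coupling. It sets out from 2: electrophilic iodination of the only two free ring carbons (NIS, MeCN, rt) should give (2,6-dihydroxy-3,5-diiodo-4-methoxyphenyl)(phenyl)methanone F1. A double Stille coupling with tributyl(3-methylbut-2-en-1-yl)stannane (Pd(PPh3)4, DMF, 90 °C) is then expected to join both chains at the less substituted allyl terminus. It comes back to the route at 9.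

Step 2. The second etherification has to take place at a hydroxyl that is hydrogen-bonded to the ketone and flanked by the twisted benzoyl group. Incomplete conversion to the mono-ether and competing C-propargylation of the electron-rich ring are the likely failures. The fallback replaces the tertiary electrophile by a primary one and builds the alkene terminus later. It sets out from 2: allyl bromide, K2CO3, DMF, 60 °C should give [4-methoxy-2,6-bis(prop-2-en-1-yloxy)phenyl](phenyl)methanone F2. Thermal double Claisen rearrangement (PhNEt2, 190–200 °C) should give [2,6-dihydroxy-4-methoxy-3,5-di(prop-2-en-1-yl)phenyl](phenyl)methanone F3. Double olefin cross-metathesis with 2-methylbut-2-ene (second-generation Grubbs catalyst, 40 °C) then converts both allyl groups into prenyl groups. It comes back to the route at 9.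

Step 1. Over-methylation and partial alkylation at O2 are likely, because only one of the two ortho hydroxyls is chelated at any moment; 2 would then have to be separated from isomeric and dimethylated material. The fallback replaces selective alkylation by exhaustive alkylation and chelation-directed dealkylation. It sets out from 1: MeI (excess), K2CO3, DMF should give phenyl(2,4,6-trimethoxyphenyl)methanone F4. A Lewis acid that binds the ketone (AlCl3, chlorobenzene, 80 °C, or excess BCl3, CH2Cl2) should then cleave only the two methyl ethers ortho to the carbonyl through six-membered chelates. It comes back to the route at 2.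

Step 3. Over-reduction of the terminal alkenes to tert-pentyl ethers is the main risk, since the alkene product is only a monosubstituted alkene, together with hydrogenolysis of the propargylic C–O bond. The fallback avoids the alkyne and the hydrogenation altogether. It sets out from 2: palladium-catalysed Tsuji–Trost O-allylation with tert-butyl 2-methylbut-3-en-2-yl carbonate F5 (prepared from 2-methylbut-3-en-2-ol and Boc2O) using Pd(PPh3)4 in THF at 0 °C is expected to deliver the phenoxide to the more substituted terminus of the π-allyl complex under kinetic control. It comes back to the route at 5.

## Further compounds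

F1 | step 4 | (2,6-dihydroxy-3,5-diiodo-4-methoxyphenyl)(phenyl)methanone | COc1c(I)c(O)c(C(=O)c2ccccc2)c(O)c1I
F2 | step 2 | [4-methoxy-2,6-bis(prop-2-en-1-yloxy)phenyl](phenyl)methanone | C=CCOc1cc(OC)cc(OCC=C)c1C(=O)c1ccccc1
F3 | step 2 | [2,6-dihydroxy-4-methoxy-3,5-di(prop-2-en-1-yl)phenyl](phenyl)methanone | COc1c(CC=C)c(O)c(C(=O)c2ccccc2)c(O)c1CC=C
F4 | step 1 | phenyl(2,4,6-trimethoxyphenyl)methanone | COc1cc(OC)c(C(=O)c2ccccc2)c(OC)c1
F5 | step 3 | tert-butyl 2-methylbut-3-en-2-yl carbonate | CC(C)(C)OC(=O)OC(C)(C)C=C
A1 | alternative 1 | phenyl[2,4,6-trihydroxy-3,5-bis(3-methylbut-2-en-1-yl)phenyl]methanone | CC(C)=CCc1c(O)c(CC=C(C)C)c(O)c(C(=O)c2ccccc2)c1O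
A2 | alternative 2 | 5-methoxy-4,6-bis(3-methylbut-2-en-1-yl)benzene-1,3-diol | COc1c(CC=C(C)C)c(O)cc(O)c1CC=C(C)C
A3 | alternative 2 | 3-hydroxy-5-methoxy-4,6-bis(3-methylbut-2-en-1-yl)phenyl benzoate | COc1c(CC=C(C)C)c(O)cc(OC(=O)c2ccccc2)c1CC=C(C)C
A4 | alternative 3 | 2-(3-methylbut-2-en-1-yl)-3-[(triisopropylsilyl)oxy]cyclobut-2-en-1-one | CC(C)=CCC1=C(O[Si](C(C)C)(C(C)C)C(C)C)CC1=O
A5 | alternative 3 | 1-methoxy-5-methylhex-4-en-1-yne | COC#CCC=C(C)C
A6 | alternative 3 | 3-methoxy-2,4-bis(3-methylbut-2-en-1-yl)-5-[(triisopropylsilyl)oxy]phenol | COc1c(CC=C(C)C)c(O)cc(O[Si](C(C)C)(C(C)C)C(C)C)c1CC=C(C)C
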